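**Plan**

- Retrosynthesis first removes the side-chain functions: the tiglate and acetate C–O bonds, the aldehyde oxygen (back to an isopropenyl methyl) and the carbinol C–H (back to the aryl ketone). This leaves a 5-acetyl-3-acyloxy-2-isopropenyl-2,3-dihydrobenzofuran.
- Enabling feature: in ring B (the dihydrofuran) C2 carries the ring oxygen O1 and the exocyclic C(=CH2) carbon and lies next to the oxygenated benzylic C3. This O1–C2(–C3–O)–C(=CH2) array is what a trans-3,4-dioxygenated 2,2-dimethylchroman gives when its ring oxygen moves from the quaternary carbon to the neighbouring carbon. The O1–C2 bond is therefore cut and O1 is returned to CMe2.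
- The chroman is traced through its 3,4-epoxide to the 2,2-dimethyl-2H-chromene and on to the 1,1-dimethylpropargyl ether of 4'-hydroxyacetophenone.
- Forward: O-propargylation, then Claisen rearrangement and electrocyclisation build the pyran on ring A (the arene). Epoxidation and anti opening follow, the oxygen shift contracts the pyran to ring B, and ester exchange, ketone reduction, tigloylation and allylic oxidation complete the side chains.
- Stereochemistry: C2 and C3 both come from the catalyst-controlled (salen)MnCl epoxidation, C3 through anti opening at the benzylic carbon and C2 through inversion in the oxygen shift. The carbinol centre comes from a CBS reduction, and the (E)-tiglate geometry is bought with the acyl chloride.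

Key step: step 5

Remark on the chemistry: the (S,S)-configured (salen)MnCl catalyst is assumed to give the (3S,4S)-epoxide, as expected for 2,2-dimethylchromenes with an acceptor at C6. If the sense proved opposite, the (R,R)-catalyst would be used.

**Route**

Step 1
Reactants: 1 4'-hydroxyacetophenone; 2 3-chloro-3-methylbut-1-yne
Product: 3 1-{4-[(2-methylbut-3-yn-2-yl)oxy]phenyl}ethan-1-one
Conditions: K2CO3, KI (cat.), CuI (cat.), acetone, reflux
Reagents that add atoms: none
Why: Copper-assisted O-alkylation of the phenoxide by the tertiary propargylic chloride (Williamson-type etherification through a copper acetylide) should give the 1,1-dimethylpropargyl ether, the acetyl group being a spectator.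

Step 2
Reactants: 3 1-{4-[(2-methylbut-3-yn-2-yl)oxy]phenyl}ethan-1-one
Product: 6 1-(2,2-dimethyl-2H-chromen-6-yl)ethan-1-one, via allenylphenol 4 (not isolated), via ortho-quinone methide 5 (not isolated)
Conditions: N,N-diethylaniline, 190 °C
Reagents that add atoms: none
Why: An aromatic propargyl Claisen rearrangement with tautomerisation gives allenylphenol 4, a 1,5-hydrogen shift turns it into ortho-quinone methide 5 and an oxa-6π electrocyclisation closes the pyran ring, the two ortho positions of the para-substituted arene being equivalent so that only the 6-acetyl chromene can form.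

Step 3
Reactants: 6 1-(2,2-dimethyl-2H-chromen-6-yl)ethan-1-one
Product: 7 (3S,4S)-6-acetyl-3,4-epoxy-2,2-dimethylchroman
Conditions: (S,S)-(salen)MnCl (5 mol%; salen = N,N'-bis(3,5-di-tert-butylsalicylidene)-1,2-cyclohexanediamine dianion), mCPBA, NMO, CH2Cl2, −78 °C
Reagents that add atoms: meta-chloroperoxybenzoic acid, O=C(OO)c1cccc(Cl)c1
Why: Jacobsen–Katsuki epoxidation, for which the cis-disubstituted, aryl-conjugated double bond of a 2,2-dimethylchromene is the best substrate class: the chiral ligand of the oxo-manganese species selects one alkene face so that both new centres (3S,4S) are set by catalyst control, and the anhydrous mCPBA/NMO protocol avoids hypochlorite, which could cleave the methyl ketone in a haloform reaction.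

Step 4
Reactants: 7 (3S,4S)-6-acetyl-3,4-epoxy-2,2-dimethylchroman
Product: 8 (3S,4R)-6-acetyl-3-hydroxy-2,2-dimethylchroman-4-yl trifluoroacetate (trans)
Conditions: CF3CO2H (3 equiv), Et3N (1 equiv), CH2Cl2, −20 to 0 °C; used without chromatography
Reagents that add atoms: trifluoroacetic acid, OC(=O)C(F)(F)F
Why: Acid-promoted epoxide opening of borderline SN2 type, in which trifluoroacetate attacks the protonated epoxide at the benzylic C4 (activated and far less hindered than the neopentyl-like C3) from the face opposite the oxygen bridge, so that C4 is inverted to R while C3 stays S, the acceptor-substituted arene and the soluble trifluoroacetate salt disfavouring a free benzylic cation that could collapse with retention.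

Step 5
Reactants: 8 (3S,4R)-6-acetyl-3-hydroxy-2,2-dimethylchroman-4-yl trifluoroacetate
Product: 12 (2S,3R)-5-acetyl-2-(prop-1-en-2-yl)-2,3-dihydro-1-benzofuran-3-yl trifluoroacetate, via triflate 9 (not isolated), via aryloxiranium ion 10 (not isolated), via tertiary cation 11 (not isolated)
Conditions: Tf2O (1.05 equiv), 2,6-di-tert-butyl-4-methylpyridine, CH2Cl2, −78 °C to rt
Reagents that add atoms: none
Why: Tf2O converts the hindered C3 hydroxyl into triflate 9, whose equatorial C3–O bond in the diequatorial half-chair lies anti to the ring bond O1–C2, so a lone pair of O1 expels triflate from the rear to give the bridged aryloxiranium ion 10, which opens at its tertiary carbon to cation 11 and then loses a methyl proton to the hindered pyridine. The closest known reaction is the 1,2-aryloxy shift that contracts 3-sulfonyloxy-2,2-dimethylchromans to 2-isopropenyl-2,3-dihydrobenzofurans (a Wagner–Meerwein-type ring contraction with heteroatom participation); only the trifluoroacetoxy group at C4 is an addition to that substrate class. Ring B therefore results from shrinking the six-membered ring: O1 attacks C3 in a 3-exo-tet sense and the original O1–CMe2 bond then breaks, so no open-chain cyclisation is involved. The new C2 centre is the old C3 with inverted geometry (its descriptor stays S because the priorities of its carbon neighbours change), while the old C4 is carried over untouched as C3 (R), so the trans-(3S,4R) substrate should give only the trans-(2S,3R) product through a stereospecific anti displacement (substrate control). The step needs oxygen migration to outrun aryl migration, acyloxy participation and triflation of the ketone, and needs proton loss from a methyl group: the ring fusion keeps the ipso p-orbital of the arene away from C3 and the trifluoroacetoxy group would not stabilise the C4 cation left by an aryl shift, the electron-poor trifluoroacetyl carbonyl is a poor neighbouring group and is gauche to the triflate in the reactive conformer, one equivalent of Tf2O at −78 °C should be consumed by the alcohol well before the aryl ketone reacts, and the bulky base reaches only the exposed methyl hydrogens.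

Step 6
Reactants: 12 (2S,3R)-5-acetyl-2-(prop-1-en-2-yl)-2,3-dihydro-1-benzofuran-3-yl trifluoroacetate
Product: 13 1-[(2S,3R)-3-hydroxy-2-(prop-1-en-2-yl)-2,3-dihydro-1-benzofuran-5-yl]ethan-1-one
Conditions: K2CO3 (cat.), MeOH, 0 °C
Reagents that add atoms: none
Why: Base-catalysed transesterification (Zemplén-type methanolysis) should remove the strongly activated trifluoroacetyl group within minutes at 0 °C without touching the ketone, the alkene or either stereocentre, because only the acyl C–O bond is broken.

Step 7
Reactants: 13 1-[(2S,3R)-3-hydroxy-2-(prop-1-en-2-yl)-2,3-dihydro-1-benzofuran-5-yl]ethan-1-one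
Product: 14 (2S,3R)-5-acetyl-2-(prop-1-en-2-yl)-2,3-dihydro-1-benzofuran-3-yl acetate
Conditions: Ac2O, pyridine, DMAP (cat.), CH2Cl2, 0 °C to rt
Reagents that add atoms: acetic anhydride, CC(=O)OC(C)=O
Why: DMAP-catalysed acylation of the secondary benzylic alcohol (nucleophilic catalysis through the N-acetylpyridinium ion) installs the acetate with retention, since the C3–O bond is not broken, and the mildly basic medium avoids acid-induced dehydration to a benzofuran.

Step 8
Reactants: 14 (2S,3R)-5-acetyl-2-(prop-1-en-2-yl)-2,3-dihydro-1-benzofuran-3-yl acetate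
Product: 16 (2S,3R)-5-[(1R)-1-hydroxyethyl]-2-(prop-1-en-2-yl)-2,3-dihydro-1-benzofuran-3-yl acetate, via borate ester 15 (not isolated)
Conditions: (S)-2-methyl-CBS-oxazaborolidine (10 mol%), catecholborane, toluene, −78 °C; then MeOH, aq. NaHCO3
Reagents that add atoms: none
Why: Corey–Bakshi–Shibata reduction, in which the ketone oxygen binds to the ring boron of the (S)-oxazaborolidine with the aryl group turned away from the catalyst and the nitrogen-bound borane delivers hydride to the Si face to give the (R)-carbinol (reagent control), catecholborane being chosen because at −78 °C it should neither hydroborate the isopropenyl group nor reduce the acetate.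

Step 9
Reactants: 16 (2S,3R)-5-[(1R)-1-hydroxyethyl]-2-(prop-1-en-2-yl)-2,3-dihydro-1-benzofuran-3-yl acetate; 17 tigloyl chloride, (2E)-2-methylbut-2-enoyl chloride
Product: 18 (1R)-1-[(2S,3R)-3-acetoxy-2-(prop-1-en-2-yl)-2,3-dihydro-1-benzofuran-5-yl]ethyl (2E)-2-methylbut-2-enoate
Conditions: pyridine, DMAP (cat.), CH2Cl2, 0 °C
Reagents that add atoms: none
Why: Acylation of the secondary alcohol by the acid chloride under DMAP catalysis (nucleophilic acyl substitution) keeps the (R) configuration because the carbinol C–O bond stays intact, and pyridine, a weak base, avoids vinylketene formation and thus deconjugation or E/Z scrambling of the tigloyl unit.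

Step 10
Reactants: 18 (1R)-1-[(2S,3R)-3-acetoxy-2-(prop-1-en-2-yl)-2,3-dihydro-1-benzofuran-5-yl]ethyl (2E)-2-methylbut-2-enoate
Product: 20 (1R)-1-[(2S,3R)-3-acetoxy-2-(3-oxoprop-1-en-2-yl)-2,3-dihydro-1-benzofuran-5-yl]ethyl (2E)-2-methylbut-2-enoate, via allylic alcohol 19 (not isolated)
Conditions: SeO2 (0.3 equiv), t-BuOOH, CH2Cl2, rt; aq. Na2S2O3 wash, then Dess–Martin periodinane, NaHCO3, CH2Cl2, 0 °C
Reagents that add atoms: tert-butyl hydroperoxide, CC(C)(C)OO (the oxygen atom is passed on through SeO2, O=[Se]=O)
Why: Riley-type allylic oxidation in its catalytic SeO2/t-BuOOH form, in which an ene reaction at the 1,1-disubstituted alkene (hydrogen taken from the methyl group, not from the hindered ring C2–H) and a 2,3-sigmatropic shift place oxygen on the former methyl carbon and restore the exocyclic methylene, the conjugated tiglate alkene being too electron-poor to compete, after which the buffered Dess–Martin oxidation converts alcohol 19 and any aldehyde already present into the enal under neutral conditions that spare the acid- and base-sensitive 3-acetoxy-dihydrobenzofuran.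

**Compound list**

1 | 4'-hydroxyacetophenone | CC(=O)c1ccc(O)cc1 | starting material
2 | 3-chloro-3-methylbut-1-yne | CC(C)(Cl)C#C | starting material
3 | 1-{4-[(2-methylbut-3-yn-2-yl)oxy]phenyl}ethan-1-one | CC(=O)c1ccc(OC(C)(C)C#C)cc1 | intermediate
4 | 1-[4-hydroxy-3-(3-methylbuta-1,2-dien-1-yl)phenyl]ethan-1-one (allenylphenol) | CC(=O)c1ccc(O)c(C=C=C(C)C)c1 | intermediate (not isolated)
5 | 4-acetyl-6-(3-methylbut-2-en-1-ylidene)cyclohexa-2,4-dien-1-one (ortho-quinone methide) | CC(=O)C1=CC(=CC=C(C)C)C(=O)C=C1 | intermediate (not isolated)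
6 | 1-(2,2-dimethyl-2H-chromen-6-yl)ethan-1-one | CC(=O)c1ccc2OC(C)(C)C=Cc2c1 | intermediate
7 | (3S,4S)-6-acetyl-3,4-epoxy-2,2-dimethylchroman | CC1(C)Oc2ccc(C(C)=O)cc2[C@@H]3O[C@H]13 | intermediate
8 | (3S,4R)-6-acetyl-3-hydroxy-2,2-dimethylchroman-4-yl trifluoroacetate | CC1(C)Oc2ccc(C(C)=O)cc2[C@@H](OC(=O)C(F)(F)F)[C@@H]1O | intermediate (precursor of the key step)
9 | (3S,4R)-6-acetyl-2,2-dimethyl-3-(trifluoromethylsulfonyloxy)chroman-4-yl trifluoroacetate | CC1(C)Oc2ccc(C(C)=O)cc2[C@@H](OC(=O)C(F)(F)F)[C@@H]1OS(=O)(=O)C(F)(F)F | intermediate (not isolated)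
10 | bridged aryloxiranium ion, O1 bonded to the aryl carbon, to CMe2 and to the old C3 (triflate counter-ion) | CC1(C)[O+]2c3ccc(C(C)=O)cc3[C@@H](OC(=O)C(F)(F)F)[C@H]12 | intermediate (not isolated)
11 | 2-[(2S,3R)-5-acetyl-3-(trifluoroacetoxy)-2,3-dihydro-1-benzofuran-2-yl]propan-2-yl cation | C[C+](C)[C@@H]1Oc2ccc(C(C)=O)cc2[C@H]1OC(=O)C(F)(F)F | intermediate (not isolated)
12 | (2S,3R)-5-acetyl-2-(prop-1-en-2-yl)-2,3-dihydro-1-benzofuran-3-yl trifluoroacetate | C=C(C)[C@@H]1Oc2ccc(C(C)=O)cc2[C@H]1OC(=O)C(F)(F)F | intermediate (product of the key step)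
13 | 1-[(2S,3R)-3-hydroxy-2-(prop-1-en-2-yl)-2,3-dihydro-1-benzofuran-5-yl]ethan-1-one | C=C(C)[C@@H]1Oc2ccc(C(C)=O)cc2[C@H]1O | intermediate
14 | (2S,3R)-5-acetyl-2-(prop-1-en-2-yl)-2,3-dihydro-1-benzofuran-3-yl acetate | C=C(C)[C@@H]1Oc2ccc(C(C)=O)cc2[C@H]1OC(C)=O | intermediate
15 | (2S,3R)-5-[(1R)-1-(1,3,2-benzodioxaborol-2-yloxy)ethyl]-2-(prop-1-en-2-yl)-2,3-dihydro-1-benzofuran-3-yl acetate (borate ester) | C=C(C)[C@@H]1Oc2ccc([C@@H](C)OB3Oc4ccccc4O3)cc2[C@H]1OC(C)=O | intermediate (not isolated)
16 | (2S,3R)-5-[(1R)-1-hydroxyethyl]-2-(prop-1-en-2-yl)-2,3-dihydro-1-benzofuran-3-yl acetate | C=C(C)[C@@H]1Oc2ccc([C@@H](C)O)cc2[C@H]1OC(C)=O | intermediate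
17 | tigloyl chloride, (2E)-2-methylbut-2-enoyl chloride | C/C=C(\C)C(Cl)=O | starting material
18 | (1R)-1-[(2S,3R)-3-acetoxy-2-(prop-1-en-2-yl)-2,3-dihydro-1-benzofuran-5-yl]ethyl (2E)-2-methylbut-2-enoate | C=C(C)[C@@H]1Oc2ccc([C@@H](C)OC(=O)/C(C)=C/C)cc2[C@H]1OC(C)=O | intermediate
19 | (1R)-1-[(2S,3R)-3-acetoxy-2-(3-hydroxyprop-1-en-2-yl)-2,3-dihydro-1-benzofuran-5-yl]ethyl (2E)-2-methylbut-2-enoate | C=C(CO)[C@@H]1Oc2ccc([C@@H](C)OC(=O)/C(C)=C/C)cc2[C@H]1OC(C)=O | intermediate (not isolated)
20 | (1R)-1-[(2S,3R)-3-acetoxy-2-(3-oxoprop-1-en-2-yl)-2,3-dihydro-1-benzofuran-5-yl]ethyl (2E)-2-methylbut-2-enoate | C=C(C=O)[C@@H]1Oc2ccc([C@@H](C)OC(=O)/C(C)=C/C)cc2[C@H]1OC(C)=O | target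

**Step count**

Total: 10 steps. Longest linear sequence: 10 steps (1 to 20); compounds 2 and 17 are purchased.

**Steps most likely to fail**

Step 5. The para acetyl group and the neighbouring trifluoroacetoxy group may slow the displacement of triflate by the ring oxygen. That would leave time for triflation of the ketone enol, for loss or O4-to-O3 shift of the trifluoroacetyl group, or for capture of the cation before proton loss. The fallback sets out from epoxide 7 and separates activation from ionisation, using a sulfonylating agent that does not attack ketones and a sturdier ester that is still electron-poor. Opening 7 with trichloroacetic acid in CH2Cl2 should give (3S,4R)-6-acetyl-3-hydroxy-2,2-dimethylchroman-4-yl trichloroacetate F1, which tolerates chromatography. Mesylation (MsCl, Et3N, CH2Cl2, 0 °C) should give the isolable (3S,4R)-6-acetyl-3-(methylsulfonyloxy)-2,2-dimethylchroman-4-yl trichloroacetate F2. Heating F2 in hexafluoroisopropanol with 2,6-lutidine (sealed vessel, about 80 °C) is a buffered solvolysis with neighbouring-oxygen participation and should give (2S,3R)-5-acetyl-2-(prop-1-en-2-yl)-2,3-dihydro-1-benzofuran-3-yl trichloroacetate F3. Methanolysis (K2CO3, MeOH) then returns to the route at alcohol 13.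

Step 4. The protonated epoxide may open through a benzylic ion pair that collapses on the face it left, giving syn addition and eroding the trans relationship. The trifluoroacetate may also be lost or shifted during isolation. The fallback sets out from epoxide 7 and fixes the inversion with a basic SN2 opening. CsOAc and AcOH in DMF at 60 °C should give (3S,4R)-6-acetyl-3-hydroxy-2,2-dimethylchroman-4-yl acetate F4; any acetyl shift to O3 is harmless here. Methanolysis (K2CO3, MeOH) should give the trans-diol 1-[(3S,4R)-3,4-dihydroxy-2,2-dimethyl-3,4-dihydro-2H-chromen-6-yl]ethan-1-one F5. One equivalent of trifluoroacetic anhydride with 2,6-lutidine in CH2Cl2 at −78 °C should acylate the less hindered benzylic hydroxyl and return to the route at 8, which is used at once in step 5.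

Step 10. The selenium ene reaction may be sluggish on an alkene flanked by two C–O bonds. Oxidation of the tiglate methyl groups or of the ring C2–H, or elimination of acetic acid towards a benzofuran, could then compete. The fallback sets out from 18 and replaces the selenium chemistry by an ene-type chlorination and an N-oxide oxidation. NaOCl with CeCl3·7H2O in CH2Cl2/H2O at 0 °C should give (1R)-1-[(2S,3R)-3-acetoxy-2-(3-chloroprop-1-en-2-yl)-2,3-dihydro-1-benzofuran-5-yl]ethyl (2E)-2-methylbut-2-enoate F6. Treatment of F6 with 4-methylmorpholine N-oxide and catalytic NaI in MeCN at rt (Kornblum-type oxidation of an allylic halide) should give the enal and so return to the route at target 20.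

**Further compounds**

F1 | step 5 | (3S,4R)-6-acetyl-3-hydroxy-2,2-dimethylchroman-4-yl trichloroacetate | CC1(C)Oc2ccc(C(C)=O)cc2[C@@H](OC(=O)C(Cl)(Cl)Cl)[C@@H]1O
F2 | step 5 | (3S,4R)-6-acetyl-3-(methylsulfonyloxy)-2,2-dimethylchroman-4-yl trichloroacetate | CC1(C)Oc2ccc(C(C)=O)cc2[C@@H](OC(=O)C(Cl)(Cl)Cl)[C@@H]1OS(C)(=O)=O
F3 | step 5 | (2S,3R)-5-acetyl-2-(prop-1-en-2-yl)-2,3-dihydro-1-benzofuran-3-yl trichloroacetate | C=C(C)[C@@H]1Oc2ccc(C(C)=O)cc2[C@H]1OC(=O)C(Cl)(Cl)Cl
F4 | step 4 | (3S,4R)-6-acetyl-3-hydroxy-2,2-dimethylchroman-4-yl acetate | CC1(C)Oc2ccc(C(C)=O)cc2[C@@H](OC(C)=O)[C@@H]1O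
F5 | step 4 | 1-[(3S,4R)-3,4-dihydroxy-2,2-dimethyl-3,4-dihydro-2H-chromen-6-yl]ethan-1-one | CC1(C)Oc2ccc(C(C)=O)cc2[C@@H](O)[C@@H]1O
F6 | step 10 | (1R)-1-[(2S,3R)-3-acetoxy-2-(3-chloroprop-1-en-2-yl)-2,3-dihydro-1-benzofuran-5-yl]ethyl (2E)-2-methylbut-2-enoate | C=C(CCl)[C@@H]1Oc2ccc([C@@H](C)OC(=O)/C(C)=C/C)cc2[C@H]1OC(C)=O
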